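## Retrosynthetic overview

1. Sideroxylonal A ⇒ biomimetic oxa-[4+2] union of two identical C13 halves: the o-quinone methide of isopentyl-diformylphloroglucinol (supplies O1, C8a, C4a, C4) and its own E-styrene tautomer (supplies C2, C3 and the 2-aryl group). The dihydropyran ring is the only ring made, and it is made last.
2. Both halves ⇒ one unprotected monomer, the benzylic carbinol 2,4,6-trihydroxy-5-(1-hydroxy-3-methylbutyl)isophthalaldehyde. One chiral phosphoric acid dehydrates it, tautomerises part of it and steers the dimerisation, setting all three stereocenters in one operation.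
3. Carbinol ⇒ mono-addition of isobutylmagnesium bromide to C3-symmetric triformylphloroglucinol.
4. Triformylphloroglucinol ⇒ phloroglucinol + hexamethylenetetramine (Duff formylation).

Assumption: triformylphloroglucinol is not counted as a cheap starting material, so it is made in the first step from phloroglucinol.

## Route

Step 1
Reactants: 1 phloroglucinol (benzene-1,3,5-triol); 2 hexamethylenetetramine
Product: 3 2,4,6-trihydroxybenzene-1,3,5-tricarbaldehyde (triformylphloroglucinol)
Conditions: HMTA (3.3 equiv), CF3CO2H, 100 °C, 2.5 h; then 3 M aq HCl, 100 °C, 1 h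
Reagents that add atoms: hexamethylenetetramine C1N2CN3CN1CN(C2)C3 (the three formyl carbons); water O (the three formyl oxygens)
Why: Threefold Duff formylation: HMTA-derived iminium ions aminomethylate each free position of the triphenol, hydride transfer gives benzyliminium ions and aqueous HCl hydrolyses them to hydrogen-bond-locked CHO groups; a known reaction whose modest yield is offset by the cost of the materials; no stereocenter.

Step 2
Reactants: 3 triformylphloroglucinol; 4 isobutylmagnesium bromide
Product: 7 rac-2,4,6-trihydroxy-5-(1-hydroxy-3-methylbutyl)benzene-1,3-dicarbaldehyde, via tris(bromomagnesium) phenoxide 5 (not isolated), via tetrakis(bromomagnesium) salt 6 (not isolated)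
Conditions: iBuMgBr (4.4 equiv), LiCl (3 equiv), THF, −40 → 0 °C; then cold 1 M aq HCl to pH 3–4, EtOAc extraction at 0 °C, concentration below 20 °C, used without silica chromatography
Reagents that add atoms: isobutylmagnesium bromide CC(C)C[Mg]Br
Why: Grignard 1,2-addition to an unprotected hydroxy-aldehyde with excess reagent (three equivalents act as base): the three phenoxide charges of 5 are shared by three Mg-chelated formyl groups, so each reacts like a magnesium salicylaldehydate, and the tetra-anion 6 resists a second addition; the carbinol center forms racemic, which does not matter because step 3 erases it.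

Step 3
Reactants: 7 rac-2,4,6-trihydroxy-5-(1-hydroxy-3-methylbutyl)benzene-1,3-dicarbaldehyde (two molecules)
Product: 10 sideroxylonal A, via o-quinone methide 8 (not isolated), via E-styrene 9 (not isolated)
Conditions: (R)-TRIP [(R)-3,3'-bis(2,4,6-triisopropylphenyl)-1,1'-binaphthalene-2,2'-diyl hydrogen phosphate] (10 mol%), 5 Å MS, PhMe/CH2Cl2 4:1, 0.1 M, 0 °C → rt, 48–72 h
Reagents that add atoms: none
Why: Proposed new method: the phosphoric acid dehydrates 7 to the hydrogen-bonded o-quinone methide 8 (as with any o-hydroxybenzyl alcohol) and its phosphate shuttles the γ-proton so that part of 8 rests as the E-styrene 9 (the usual leak of alkyl o-quinone methides to o-vinylphenols); the catalyst-bound pair then undergoes an asynchronous inverse-demand oxa-[4+2] in which C-β of 9 attacks the methide carbon of 8 and the carbonyl oxygen closes on the benzylic carbon; the phosphate bridges the OH of protonated 8 and an ortho-OH of 9, which places the aryl group of 9 exo and its isopropyl group endo (3,4-cis, isobutyl pseudoaxial away from the peri 5-OH), suprafacial addition to the E-alkene gives 2,3-trans (also the thermodynamic outcome, since C2 can epimerise by acid-mediated ring opening), and the binaphthyl pocket selects the face leading to (2R,3R,4S); closest known reactions are chiral phosphoric acid-catalysed [4+2] cycloadditions of in situ o-quinone methides with o-hydroxystyrenes and the acid-catalysed dimerisation of o-vinylphenols to 2-(2-hydroxyphenyl)-4-alkylchromans.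

## Compound list

1 | phloroglucinol (benzene-1,3,5-triol) | Oc1cc(O)cc(O)c1 | starting material
2 | hexamethylenetetramine (HMTA, 1,3,5,7-tetraazaadamantane) | C1N2CN3CN1CN(C2)C3 | starting material
3 | 2,4,6-trihydroxybenzene-1,3,5-tricarbaldehyde (triformylphloroglucinol) | O=Cc1c(O)c(C=O)c(O)c(C=O)c1O | intermediate
4 | isobutylmagnesium bromide (2-methylpropylmagnesium bromide) | CC(C)C[Mg]Br | starting material
5 | tris(bromomagnesium) phenoxide of 3 | O=Cc1c(O[Mg]Br)c(C=O)c(O[Mg]Br)c(C=O)c1O[Mg]Br | intermediate
6 | tetrakis(bromomagnesium) salt of 7 (benzylic alkoxide plus three phenoxides, racemic) | CC(C)CC(O[Mg]Br)c1c(O[Mg]Br)c(C=O)c(O[Mg]Br)c(C=O)c1O[Mg]Br | intermediate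
7 | rac-2,4,6-trihydroxy-5-(1-hydroxy-3-methylbutyl)benzene-1,3-dicarbaldehyde (racemic at the carbinol carbon) | CC(C)CC(O)c1c(O)c(C=O)c(O)c(C=O)c1O | intermediate
8 | (5E)-2,4-dihydroxy-5-(3-methylbutylidene)-6-oxocyclohexa-1,3-diene-1,3-dicarbaldehyde (o-quinone methide, isobutyl group anti to the ring C=O) | CC(C)C/C=C1/C(=O)C(C=O)=C(O)C(C=O)=C1O | intermediate
9 | 2,4,6-trihydroxy-5-[(1E)-3-methylbut-1-en-1-yl]benzene-1,3-dicarbaldehyde (E-styrene) | CC(C)/C=C/c1c(O)c(C=O)c(O)c(C=O)c1O | intermediate
10 | sideroxylonal A, (2R,3R,4S)-2-(3,5-diformyl-2,4,6-trihydroxyphenyl)-5,7-dihydroxy-4-(2-methylpropyl)-3-(propan-2-yl)-3,4-dihydro-2H-chromene-6,8-dicarbaldehyde (2-aryl and 3-isopropyl trans, 3-isopropyl and 4-isobutyl cis) | CC(C)C[C@@H]1c2c(O)c(C=O)c(O)c(C=O)c2O[C@@H](c2c(O)c(C=O)c(O)c(C=O)c2O)[C@@H]1C(C)C | target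

## Step count and risks

Total step count: 3. Longest linear sequence: 3 steps (1 → 3 → 7 → 10).

The three steps most likely to fail, most risky first:

**Step 3, the asymmetric dimerisation.** Three things can go wrong:
- The acidic polyphenols 7 and 10 may catalyse a racemic background reaction.
- The diastereomeric chromans (3,4-trans or 2,3-cis) may compete with the 2,3-trans-3,4-cis isomer.
- The sense of induction of the (R)-acid cannot be predicted with confidence. If the antipode predominates, the (S)-acid is used; if ionisation is slow, the N-triflyl phosphoramide analogue of the catalyst is tried.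

Fallback: setting out from 7, the dimerisation is run with an achiral acid (diphenyl phosphate, 10 mol%, PhMe, rt). This gives racemic sideroxylonal A, that is, 10 together with its mirror image (2S,3S,4R)-sideroxylonal A F1. The racemate is separated from its diastereomers by chromatography or crystallisation and then resolved by preparative HPLC on an amylose tris(3,5-dimethylphenylcarbamate) phase (hexane/iPrOH with 0.1% CF3CO2H). The fallback comes back to the route at 10.

**Step 2, the Grignard mono-addition.** The polyanion 5 may be insoluble or too unreactive, the isobutyl reagent may reduce by β-hydride transfer, a second addition may occur, or 7 may ionise during the acidic work-up.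

Fallback: setting out from 1, the isobutyl-bearing carbon is installed with the arene as nucleophile, and the quinone methide is reached by oxidation:
- Friedel–Crafts acylation with isovaleryl chloride (AlCl3, PhNO2/CH2Cl2, rt → 50 °C) gives 3-methyl-1-(2,4,6-trihydroxyphenyl)butan-1-one F2.
- Ionic hydrogenation (Et3SiH, CF3CO2H, rt) gives 2-(3-methylbutyl)benzene-1,3,5-triol F3.
- Vilsmeier–Haack diformylation (POCl3, DMF, EtOAc, rt; then H2O, 60 °C) gives 2,4,6-trihydroxy-5-(3-methylbutyl)benzene-1,3-dicarbaldehyde F4.
- Benzylic dehydrogenation with DDQ (1.0 equiv, MeNO2, 0 °C) gives the o-quinone methide.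

The precipitated hydroquinone is filtered off cold and (R)-TRIP is added to the filtrate as in step 3. The fallback comes back to the route at 8.

**Step 1, the threefold Duff formylation.** Yields are low because phloroglucinol is partly consumed in methylene-bridged oligomers before all three positions are formylated.

Fallback: setting out from 1, Vilsmeier–Haack diformylation (POCl3, DMF, EtOAc, rt; then H2O) gives 2,4,6-trihydroxybenzene-1,3-dicarbaldehyde F5. This has a single nucleophilic position left and cannot oligomerise. A single Duff formylation (HMTA, CF3CO2H, 90 °C; then 3 M aq HCl) completes the substitution. The fallback comes back to the route at 3.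

## Further compounds

F1 | step 3 | (2S,3S,4R)-enantiomer of sideroxylonal A (formed 1:1 with 10 in the racemate) | CC(C)C[C@H]1c2c(O)c(C=O)c(O)c(C=O)c2O[C@H](c2c(O)c(C=O)c(O)c(C=O)c2O)[C@H]1C(C)C
F2 | step 2 | 3-methyl-1-(2,4,6-trihydroxyphenyl)butan-1-one | CC(C)CC(=O)c1c(O)cc(O)cc1O
F3 | step 2 | 2-(3-methylbutyl)benzene-1,3,5-triol | CC(C)CCc1c(O)cc(O)cc1O
F4 | step 2 | 2,4,6-trihydroxy-5-(3-methylbutyl)benzene-1,3-dicarbaldehyde | CC(C)CCc1c(O)c(C=O)c(O)c(C=O)c1O
F5 | step 1 | 2,4,6-trihydroxybenzene-1,3-dicarbaldehyde | O=Cc1c(O)cc(O)c(C=O)c1O
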